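The seven-membered ring is traced back to a cyclopropane. In the target, quaternary C1 and C5 are shared by the five-membered ring (C1–C5) and the seven-membered ring (C1, C5–C10), so C1, C5 and C10 can first be tied into a three-membered ring on a limonene-derived cyclopentane. A cis-divinylcyclopropane Cope shift then joins C7 to C8, breaks C5–C10 and gives the whole hydroazulene in one operation, with C1 already quaternary, C6 as a silyl enol ether and C9=C10 placed for oxygen transposition to C10. The precursor is a bicyclo[3.1.0]hexane carrying a 1-(triethylsilyloxy)vinyl group on C5 and an (E)-propenyl group on C10, set cis by a lactone tether during cyclopropanation.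

Key step: step 14

Remark: carbon numbers are those of the target skeleton ("daucane": C1 quaternary C–CH3, C2 and C3 CH2, C4 carbinol carbon with isopropyl, C5 ring-fusion CH, C6 to C10 round the seven-membered ring, methyl on C8). α is the face of the C1 methyl group, β the other face. Compound 6 is carried as both carbinol epimers because step 5 removes that centre.

Step 1
Reactants: 1 (S)-limonene
Product: 2 (S)-p-menth-1-ene
Conditions: H2 (1 atm), RhCl(PPh3)3 (1 mol %), PhH–EtOH, rt
Reagents that add atoms: none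
Why: Homogeneous hydrogenation with RhCl(PPh3)3 should reduce the 1,1-disubstituted side-chain alkene much faster than the trisubstituted ring alkene and leaves the stereocentre (future C4) untouched.

Step 2
Reactants: 2 (S)-p-menth-1-ene
Product: 4 (3S)-6-oxo-3-(propan-2-yl)heptanal, via secondary ozonide 3 (not isolated)
Conditions: O3, CH2Cl2, −78 °C; then Me2S, −78 °C → rt
Reagents that add atoms: ozone, [O-][O+]=O
Why: Ozonolysis with reductive work-up cleaves the only alkene to the keto aldehyde without touching the stereocentre.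

Step 3
Reactants: 4 (3S)-6-oxo-3-(propan-2-yl)heptanal
Product: 5 (5R)-2-methyl-5-(propan-2-yl)cyclopent-1-ene-1-carbaldehyde
Conditions: piperidine, AcOH, PhH, reflux (Dean–Stark)
Reagents that add atoms: none
Why: Amine-mediated intramolecular aldol condensation, in which the aldehyde enamine attacks the methyl ketone, closes the five-membered ring and dehydrates to the tetrasubstituted enal with the stereocentre intact.

Step 4
Reactants: 5 (5R)-2-methyl-5-(propan-2-yl)cyclopent-1-ene-1-carbaldehyde
Product: 6 1-[(5R)-2-methyl-5-(propan-2-yl)cyclopent-1-en-1-yl]ethan-1-ol, both carbinol epimers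
Conditions: MeMgBr, Et2O, −78 → 0 °C
Reagents that add atoms: methylmagnesium bromide, C[Mg]Br
Why: Grignard 1,2-addition to the hindered enal brings in C7; the new carbinol centre forms without control and is erased in step 5.

Step 5
Reactants: 6 1-[(5R)-2-methyl-5-(propan-2-yl)cyclopent-1-en-1-yl]ethan-1-ol
Product: 7 1-[(5R)-2-methyl-5-(propan-2-yl)cyclopent-1-en-1-yl]ethan-1-one
Conditions: Dess–Martin periodinane, CH2Cl2, rt
Reagents that add atoms: none
Why: Dess–Martin oxidation of the secondary allylic alcohol gives the methyl ketone under neutral conditions that do not move the double bond.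

Step 6
Reactants: 7 1-[(5R)-2-methyl-5-(propan-2-yl)cyclopent-1-en-1-yl]ethan-1-one
Product: 8 (1R)-1-[(5R)-2-methyl-5-(propan-2-yl)cyclopent-1-en-1-yl]ethan-1-ol
Conditions: (S)-2-methyl-CBS-oxazaborolidine (20 mol %), catecholborane, PhMe, −78 °C
Reagents that add atoms: none
Why: CBS reduction, in which the oxazaborolidine distinguishes the bulky cyclopentenyl group from methyl, should set the (R)-carbinol (future C6) by reagent control, the configuration matched to the cyclopropanation in step 9.

Step 7
Reactants: 8 (1R)-1-[(5R)-2-methyl-5-(propan-2-yl)cyclopent-1-en-1-yl]ethan-1-ol; 9 bromoacetyl bromide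
Product: 10 (1R)-1-[(5R)-2-methyl-5-(propan-2-yl)cyclopent-1-en-1-yl]ethyl bromoacetate
Conditions: pyridine, CH2Cl2, 0 °C
Reagents that add atoms: bromoacetyl bromide (9), BrCC(Br)=O
Why: Acylation of the secondary alcohol with the acid bromide installs the two carbons that become C9 and C10.

Step 8
Reactants: 10 (1R)-1-[(5R)-2-methyl-5-(propan-2-yl)cyclopent-1-en-1-yl]ethyl bromoacetate
Product: 11 (1R)-1-[(5R)-2-methyl-5-(propan-2-yl)cyclopent-1-en-1-yl]ethyl diazoacetate
Conditions: N,N'-ditosylhydrazine, DBU, THF, 0 °C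
Reagents that add atoms: N,N'-bis(4-methylbenzenesulfonyl)hydrazine, Cc1ccc(cc1)S(=O)(=O)NNS(=O)(=O)c1ccc(C)cc1
Why: N-Alkylation of ditosylhydrazine by the bromoacetate followed by base-induced loss of two sulfinates gives the diazoacetate under conditions that the allylic ester tolerates.

Step 9
Reactants: 11 (1R)-1-[(5R)-2-methyl-5-(propan-2-yl)cyclopent-1-en-1-yl]ethyl diazoacetate
Product: 12 cyclopropane-fused γ-lactone C5–C6H(CH3)–O–C9(=O)–C10 on 1-methyl-4-isopropylbicyclo[3.1.0]hexane (cyclopropane C1–C5–C10; C10 on the cyclopentane face opposite the isopropyl group; C6 methyl on the lactone face turned away from C1)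
Conditions: Rh2(OAc)4 (1 mol %), CH2Cl2, 40 °C, slow addition
Reagents that add atoms: none
Why: Intramolecular cyclopropanation of an allylic diazoacetate by a rhodium carbenoid: the five-membered lactone tether forces C9 on C10 to be cis to C6 on C5, the carbenoid adds to the alkene face opposite the C4 isopropyl group (which fixes C1 and C5), and the (R)-carbinol reinforces that facial choice by keeping its methyl group on the open lactone face.

Step 10
Reactants: 12 cyclopropane-fused γ-lactone
Product: 13 the corresponding lactol (C9 hemiacetal, both anomers)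
Conditions: i-Bu2AlH, CH2Cl2, −78 °C
Reagents that add atoms: none
Why: Half-reduction of the lactone at low temperature stops at the aluminium hemiacetal and exposes C9 at the aldehyde oxidation level.

Step 11
Reactants: 13 lactol; 14 5-(ethylsulfonyl)-1-phenyl-1H-tetrazole
Product: 15 (1R)-1-[4-isopropyl-1-methyl-10-((E)-prop-1-enyl)bicyclo[3.1.0]hex-5-yl]ethan-1-ol (target numbering; propenyl exo, cis to the C5 side chain; C10 anti to isopropyl)
Conditions: KN(SiMe3)2 (excess), DME, −60 °C → rt
Reagents that add atoms: 5-(ethylsulfonyl)-1-phenyl-1H-tetrazole (14), CCS(=O)(=O)c1nnnn1-c1ccccc1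
Why: Julia–Kocienski olefination of the ring-opened hydroxy aldehyde form of the lactol; the phenyltetrazolyl sulfone with a potassium base in DME should give the (E)-alkene, and the cyclopropyl α-hydrogen at C10 resists enolisation, so the cis arrangement is kept.

Step 12
Reactants: 15 (1R)-1-[4-isopropyl-1-methyl-10-((E)-prop-1-enyl)bicyclo[3.1.0]hex-5-yl]ethan-1-ol
Product: 16 1-[4-isopropyl-1-methyl-10-((E)-prop-1-enyl)bicyclo[3.1.0]hex-5-yl]ethan-1-one
Conditions: Dess–Martin periodinane, pyridine, CH2Cl2, 0 °C → rt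
Reagents that add atoms: none
Why: Buffered Dess–Martin oxidation converts the cyclopropyl carbinol into the methyl ketone without acid that could open the vinylcyclopropane.

Step 13
Reactants: 16 1-[4-isopropyl-1-methyl-10-((E)-prop-1-enyl)bicyclo[3.1.0]hex-5-yl]ethan-1-one
Product: 17 4-isopropyl-1-methyl-10-[(E)-prop-1-enyl]-5-[1-(triethylsilyloxy)vinyl]bicyclo[3.1.0]hexane (target numbering)
Conditions: LiN(i-Pr)2, Et3SiCl, THF, −78 °C
Reagents that add atoms: chlorotriethylsilane, CC[Si](Cl)(CC)CC
Why: The ketone can enolise only toward its methyl group because C5 is quaternary, so deprotonation with in situ silylation gives a single 2-silyloxydiene; the triethylsilyl ether survives handling and heating better than a trimethylsilyl ether and is still small enough for steps 14 and 15.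

Step 14
Reactants: 17 4-isopropyl-1-methyl-10-[(E)-prop-1-enyl]-5-[1-(triethylsilyloxy)vinyl]bicyclo[3.1.0]hexane
Product: 18 4-isopropyl-1,8-dimethyl-6-(triethylsilyloxy)bicyclo[5.3.0]deca-5,9-diene (target numbering; 1α-methyl, 4α-isopropyl, 8β-methyl)
Conditions: PhMe (degassed), trace Et3N, 80 → 110 °C, sealed tube
Reagents that add atoms: none
Why: Concerted [3,3]-sigmatropic (Cope) shift of a cis-1,2-dialkenylcyclopropane through the boat transition state, in which C7 and C8 bond above the three-membered ring while the strained C5–C10 bond breaks. The closest known reaction type is the divinylcyclopropane–cycloheptadiene rearrangement of 2-silyloxy-substituted substrates used for cycloheptadiene annulation. The seven-membered ring (C1, C5, C6, C7, C8, C9, C10) closes by pericyclic ring enlargement of the cyclopropane, the two alkene termini bonding to each other, so both new ring alkenes (C5=C6 and C9=C10) are cis. The one new stereocentre, C8, is controlled by the (E)-geometry of the propenyl group, whose methyl stays outside the boat so that H8 ends on the α-face with the C1 methyl group. The step needs the [3,3] shift to outrun the homodienyl 1,5-hydrogen shift from the cis C1 methyl group and needs both alkenyl groups on one cyclopropane face. The lactone-derived cis arrangement, the outward terminal methyl, the silyloxy donor and the release of ring strain secure this, and quaternary C1 blocks any further hydrogen shift in the product.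

Step 15
Reactants: 18 4-isopropyl-1,8-dimethyl-6-(triethylsilyloxy)bicyclo[5.3.0]deca-5,9-diene
Product: 19 dauca-4,9-dien-6-one (1α-methyl, 8β-methyl)
Conditions: Pd(OAc)2 (1.1 equiv), MeCN, rt
Reagents that add atoms: none
Why: Saegusa–Ito oxidation: the palladium enolate formed at C5 can undergo syn β-hydride elimination only with H4 (C1 has no hydrogen), so the C4=C5–C6 enone forms regiospecifically.

Step 16
Reactants: 19 dauca-4,9-dien-6-one
Product: 20 4β,5β-epoxydauc-9-en-6-one
Conditions: 30% H2O2, NaOH (cat.), MeOH, 0 °C → rt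
Reagents that add atoms: hydrogen peroxide, OO
Why: Weitz–Scheffer epoxidation: hydroperoxide should add to C4 from the β-face, anti to the C1 methyl group, and the enolate closes the 4β,5β-epoxide, which sets the C4 carbinol configuration; the isolated C9=C10 alkene is inert.

Step 17
Reactants: 20 4β,5β-epoxydauc-9-en-6-one
Product: 21 4β-hydroxy-5βH-dauc-9-en-6-one
Conditions: SmI2, THF–MeOH, −90 °C
Reagents that add atoms: none
Why: Single-electron reduction of the α,β-epoxy ketone cleaves the C5–O bond to a samarium enolate, which should be protonated at C5 from the β-face, away from the C1 methyl and C4 isopropyl groups, giving the trans-fused ketol with H5 cis to the C4 hydroxyl.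

Step 18
Reactants: 21 4β-hydroxy-5βH-dauc-9-en-6-one
Product: 22 5βH-dauc-9-ene-4β,6α-diol
Conditions: NaBH4, CeCl3·7H2O, MeOH, −40 °C
Reagents that add atoms: none
Why: Hydride should attack C6 from the β-face because the α-face is screened by the C1 methyl and C4 isopropyl groups, giving the 6α-alcohol, while CeCl3 keeps the medium non-basic so the β-hydroxy ketone neither epimerises nor undergoes retro-aldol cleavage.

Step 19
Reactants: 22 5βH-dauc-9-ene-4β,6α-diol; 23 4-(tert-butyldimethylsilyloxy)benzoic acid
Product: 24 4β-hydroxy-5βH-dauc-9-en-6α-yl 4-(tert-butyldimethylsilyloxy)benzoate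
Conditions: DCC, DMAP (cat.), CH2Cl2, rt
Reagents that add atoms: 4-(tert-butyldimethylsilyloxy)benzoic acid (23), CC(C)(C)[Si](C)(C)Oc1ccc(cc1)C(O)=O
Why: Steglich esterification acylates only the secondary C6 hydroxyl, the tertiary C4 hydroxyl being too hindered to react.

Step 20
Reactants: 24 4β-hydroxy-5βH-dauc-9-en-6α-yl 4-(tert-butyldimethylsilyloxy)benzoate
Product: 26 4β,10α-dihydroxy-5βH-dauc-8-en-6α-yl 4-(tert-butyldimethylsilyloxy)benzoate, via allylic 10α-hydroperoxide 25 (not isolated)
Conditions: O2, hν (visible), tetraphenylporphyrin (cat.), CH2Cl2, 0 °C; then PPh3, 0 °C → rt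
Reagents that add atoms: dioxygen, O=O
Why: Schenck ene reaction: singlet oxygen can abstract only H8 (C1 carries no hydrogen) and does so suprafacially, so oxygen arrives at C10 on the α-face where H8 lies and the alkene moves to C8=C9; PPh3 then reduces the hydroperoxide with retention.

Step 21
Reactants: 26 4β,10α-dihydroxy-5βH-dauc-8-en-6α-yl 4-(tert-butyldimethylsilyloxy)benzoate; 27 3-methylbutanoic anhydride
Product: 28 4β-hydroxy-10α-(3-methylbutanoyloxy)-5βH-dauc-8-en-6α-yl 4-(tert-butyldimethylsilyloxy)benzoate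
Conditions: DMAP, Et3N, CH2Cl2, rt
Reagents that add atoms: 3-methylbutanoic anhydride (27), CC(C)CC(=O)OC(=O)CC(C)C
Why: DMAP-catalysed acylation of the secondary allylic C10 hydroxyl; the tertiary C4 hydroxyl is inert under these conditions.

Step 22
Reactants: 28 4β-hydroxy-10α-(3-methylbutanoyloxy)-5βH-dauc-8-en-6α-yl 4-(tert-butyldimethylsilyloxy)benzoate
Product: 29 4β-hydroxy-10α-(3-methylbutanoyloxy)-5βH-dauc-8-en-6α-yl 4-hydroxybenzoate (target)
Conditions: Bu4NF, AcOH, THF, 0 °C
Reagents that add atoms: none
Why: Buffered fluoride cleaves the aryl silyl ether selectively and leaves both esters, the tertiary alcohol and the alkene untouched.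

Compound list

1 | (S)-limonene, (4S)-1-methyl-4-(prop-1-en-2-yl)cyclohex-1-ene | CC1=CC[C@H](CC1)C(C)=C | starting material
2 | (S)-p-menth-1-ene, (4S)-1-methyl-4-(propan-2-yl)cyclohex-1-ene | CC1=CC[C@H](CC1)C(C)C | intermediate
3 | secondary ozonide of 2 (1,2,4-trioxolane across the former alkene carbons, both bridgehead diastereomers) | CC12CC[C@H](C(C)C)CC(OO1)O2 | intermediate (not isolated)
4 | (3S)-6-oxo-3-(propan-2-yl)heptanal | CC(=O)CC[C@@H](CC=O)C(C)C | intermediate
5 | (5R)-2-methyl-5-(propan-2-yl)cyclopent-1-ene-1-carbaldehyde | CC1=C(C=O)[C@H](CC1)C(C)C | intermediate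
6 | 1-[(5R)-2-methyl-5-(propan-2-yl)cyclopent-1-en-1-yl]ethan-1-ol, both carbinol epimers | CC1=C(C(C)O)[C@H](CC1)C(C)C | intermediate
7 | 1-[(5R)-2-methyl-5-(propan-2-yl)cyclopent-1-en-1-yl]ethan-1-one | CC1=C(C(C)=O)[C@H](CC1)C(C)C | intermediate
8 | (1R)-1-[(5R)-2-methyl-5-(propan-2-yl)cyclopent-1-en-1-yl]ethan-1-ol | CC1=C([C@@H](C)O)[C@H](CC1)C(C)C | intermediate
9 | bromoacetyl bromide | BrCC(Br)=O | starting material
10 | (1R)-1-[(5R)-2-methyl-5-(propan-2-yl)cyclopent-1-en-1-yl]ethyl bromoacetate | CC1=C([C@@H](C)OC(=O)CBr)[C@H](CC1)C(C)C | intermediate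
11 | (1R)-1-[(5R)-2-methyl-5-(propan-2-yl)cyclopent-1-en-1-yl]ethyl diazoacetate | CC1=C([C@@H](C)OC(=O)C=[N+]=[N-])[C@H](CC1)C(C)C | intermediate
12 | cyclopropane-fused γ-lactone C5–C6H(CH3)–O–C9(=O)–C10 on 1-methyl-4-isopropylbicyclo[3.1.0]hexane; C10 anti to isopropyl, C6 methyl on the lactone face away from C1 | O=C1O[C@H](C)[C@@]23[C@@H](C(C)C)CC[C@]2(C)[C@@H]13 | intermediate
13 | lactol of 12 (C9 hemiacetal, both anomers) | OC1O[C@H](C)[C@@]23[C@@H](C(C)C)CC[C@]2(C)[C@@H]13 | intermediate
14 | 5-(ethylsulfonyl)-1-phenyl-1H-tetrazole | CCS(=O)(=O)c1nnnn1-c1ccccc1 | starting material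
15 | (1R)-1-[4-isopropyl-1-methyl-10-((E)-prop-1-enyl)bicyclo[3.1.0]hex-5-yl]ethan-1-ol (target numbering; propenyl exo, cis to the C5 side chain) | C[C@@H](O)[C@@]12[C@@H](C(C)C)CC[C@]1(C)[C@H]2/C=C/C | intermediate
16 | 1-[4-isopropyl-1-methyl-10-((E)-prop-1-enyl)bicyclo[3.1.0]hex-5-yl]ethan-1-one | CC(=O)[C@@]12[C@@H](C(C)C)CC[C@]1(C)[C@H]2/C=C/C | intermediate
17 | 4-isopropyl-1-methyl-10-[(E)-prop-1-enyl]-5-[1-(triethylsilyloxy)vinyl]bicyclo[3.1.0]hexane | C=C(O[Si](CC)(CC)CC)[C@@]12[C@@H](C(C)C)CC[C@]1(C)[C@H]2/C=C/C | intermediate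
18 | 4-isopropyl-1,8-dimethyl-6-(triethylsilyloxy)bicyclo[5.3.0]deca-5,9-diene (1α-methyl, 4α-isopropyl, 8β-methyl) | C[C@H]1C=C[C@@]2(C)CC[C@H](C(C)C)C2=C(O[Si](CC)(CC)CC)C1 | intermediate
19 | dauca-4,9-dien-6-one (1α-methyl, 8β-methyl) | C[C@H]1C=C[C@@]2(C)CCC(C(C)C)=C2C(=O)C1 | intermediate
20 | 4β,5β-epoxydauc-9-en-6-one | C[C@H]1C=C[C@@]2(C)CC[C@@]3(C(C)C)O[C@@]23C(=O)C1 | intermediate
21 | 4β-hydroxy-5βH-dauc-9-en-6-one | C[C@H]1C=C[C@@]2(C)CC[C@](O)(C(C)C)[C@@H]2C(=O)C1 | intermediate
22 | 5βH-dauc-9-ene-4β,6α-diol | C[C@H]1C=C[C@@]2(C)CC[C@](O)(C(C)C)[C@@H]2[C@H](O)C1 | intermediate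
23 | 4-(tert-butyldimethylsilyloxy)benzoic acid | CC(C)(C)[Si](C)(C)Oc1ccc(cc1)C(O)=O | starting material
24 | 4β-hydroxy-5βH-dauc-9-en-6α-yl 4-(tert-butyldimethylsilyloxy)benzoate | C[C@H]1C=C[C@@]2(C)CC[C@](O)(C(C)C)[C@@H]2[C@H](OC(=O)c2ccc(O[Si](C)(C)C(C)(C)C)cc2)C1 | intermediate
25 | 10α-hydroperoxy-4β-hydroxy-5βH-dauc-8-en-6α-yl 4-(tert-butyldimethylsilyloxy)benzoate | CC1=C[C@H](OO)[C@@]2(C)CC[C@](O)(C(C)C)[C@@H]2[C@H](OC(=O)c2ccc(O[Si](C)(C)C(C)(C)C)cc2)C1 | intermediate (not isolated)
26 | 4β,10α-dihydroxy-5βH-dauc-8-en-6α-yl 4-(tert-butyldimethylsilyloxy)benzoate | CC1=C[C@H](O)[C@@]2(C)CC[C@](O)(C(C)C)[C@@H]2[C@H](OC(=O)c2ccc(O[Si](C)(C)C(C)(C)C)cc2)C1 | intermediate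
27 | 3-methylbutanoic anhydride | CC(C)CC(=O)OC(=O)CC(C)C | starting material
28 | 4β-hydroxy-10α-(3-methylbutanoyloxy)-5βH-dauc-8-en-6α-yl 4-(tert-butyldimethylsilyloxy)benzoate | CC1=C[C@H](OC(=O)CC(C)C)[C@@]2(C)CC[C@](O)(C(C)C)[C@@H]2[C@H](OC(=O)c2ccc(O[Si](C)(C)C(C)(C)C)cc2)C1 | intermediate
29 | 4β-hydroxy-10α-(3-methylbutanoyloxy)-5βH-dauc-8-en-6α-yl 4-hydroxybenzoate | CC1=C[C@H](OC(=O)CC(C)C)[C@@]2(C)CC[C@](O)(C(C)C)[C@@H]2[C@H](OC(=O)c2ccc(O)cc2)C1 | target

Total step count: 22. Longest linear sequence: 22 steps (from 1).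

Steps most likely to fail

1. Step 14. The cis C1 methyl group crowds the boat transition state, so the [3,3] shift may be overtaken by the homodienyl 1,5-hydrogen shift from that methyl group, which opens the cyclopropane to a 1,4-diene instead of enlarging the ring. The fallback sets out from 7 and comes back at 18, and closes the seven-membered ring by olefin metathesis instead. Conjugate addition of a vinyl cuprate (CH2=CHMgBr, CuI, Me3SiCl, THF, −40 °C) to 7, anti to the isopropyl group, should give 1-[2-ethenyl-2-methyl-5-(propan-2-yl)cyclopentyl]ethan-1-one F1 with C1 quaternary (both C5 epimers are usable). Kinetic enolisation (LiN(i-Pr)2, Me3SiCl, THF, −78 °C) gives the methyl-side trimethylsilyl enol ether F2. Iridium-catalysed branched allylation with (E)-but-2-enyl methyl carbonate ([Ir(cod)Cl]2, a phosphoramidite ligand of the enantiomer that gives (R)-C8, CsF, ZnF2) gives the (3R)-3-methylpent-4-enoyl ketone F3. Ring-closing metathesis with the second-generation Grubbs catalyst closes C9=C10 to the bicyclic ketone 5ξH-dauc-9-en-6-one F4. Thermodynamic silylation toward the ring-fusion carbon (Et3SiOTf, Et3N, CH2Cl2, rt) then gives 18.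

2. Step 16. Hydroperoxide addition to the fully substituted, isopropyl-bearing C4 may be slow and may not discriminate between the two faces of the enone. The fallback sets out from 19 and comes back at 21. Copper-catalysed conjugate borylation (CuCl, NaOt-Bu, a chiral bisphosphine, B2pin2, MeOH, THF), in which the ligand and not the substrate selects the β-face, should give the 4β-(pinacolboryl) ketone F5. Oxidation with NaBO3·4H2O, which proceeds with retention at carbon, then gives 21 without passing through epoxide 20.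

3. Step 20. Photo-oxygenation of the 1,2-disubstituted alkene may be slow, so that sensitiser bleaching and unselective oxidation compete during long irradiation. The fallback sets out from 24 and comes back at 26. Allylic oxidation with hexavalent chromium (CrO3·3,5-dimethylpyrazole, CH2Cl2, −20 °C) removes the same tertiary allylic hydrogen and, after allylic shift of the chromate ester, should give the transposed enone 4β-hydroxy-10-oxo-5βH-dauc-8-en-6α-yl 4-(tert-butyldimethylsilyloxy)benzoate F6. Reduction with NaBH4 and CeCl3·7H2O in MeOH, with hydride arriving on the β-face opposite the C1 methyl group, then gives the 10α-alcohol 26.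

Further compounds

F1 | step 14 | 1-[2-ethenyl-2-methyl-5-(propan-2-yl)cyclopentyl]ethan-1-one (vinyl anti to isopropyl, C5 epimers) | CC(=O)C1[C@@H](C(C)C)CC[C@]1(C)C=C
F2 | step 14 | trimethylsilyl enol ether of F1 on the methyl side | C=C(O[Si](C)(C)C)C1[C@@H](C(C)C)CC[C@]1(C)C=C
F3 | step 14 | (3R)-1-[2-ethenyl-2-methyl-5-(propan-2-yl)cyclopentyl]-3-methylpent-4-en-1-one | C[C@@H](C=C)CC(=O)C1[C@@H](C(C)C)CC[C@]1(C)C=C
F4 | step 14 | 5ξH-dauc-9-en-6-one (1α-methyl, 4α-isopropyl, 8β-methyl) | C[C@H]1C=C[C@@]2(C)CC[C@H](C(C)C)C2C(=O)C1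
F5 | step 16 | 4β-(4,4,5,5-tetramethyl-1,3,2-dioxaborolan-2-yl)-5βH-dauc-9-en-6-one | C[C@H]1C=C[C@@]2(C)CC[C@](B3OC(C)(C)C(C)(C)O3)(C(C)C)[C@@H]2C(=O)C1
F6 | step 20 | 4β-hydroxy-10-oxo-5βH-dauc-8-en-6α-yl 4-(tert-butyldimethylsilyloxy)benzoate | CC1=CC(=O)[C@@]2(C)CC[C@](O)(C(C)C)[C@@H]2[C@H](OC(=O)c2ccc(O[Si](C)(C)C(C)(C)C)cc2)C1
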